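**Retrosynthetic overview**
1. The target diacetate comes from the meso triol by acetylating its two secondary OH groups. The triol comes from 4,5-trans-dihydroxy-5-undecanoylcyclopent-2-enone by 1,2-reduction of the ring C=O.
2. The cyclopentenone is opened at C4–C5 (intramolecular aldol) to (Z)-5-hydroxy-4,6-dioxohexadec-2-enal. That enal comes from oxidising the furan of a 2-furyl acyloin, so the furan supplies four of the five ring carbons.
3. The key C–C disconnection is the carbinol–ketone bond of the acyloin. Undecanal serves as an undecanoyl anion (Breslow intermediate of a triazolylidene carbene) and furfural as the acceptor, so two aldehyde carbons are joined.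
4. Ring order: the purchased furan is opened, and the cyclopentene, the only ring formed in the route, is closed in the same flask in step 2.

Assumption: the drawn structure has an internal mirror plane (the two acetoxy carbons are an R/S pair and the carbinol carbon is pseudoasymmetric, r). It is therefore an achiral meso compound, only relative configuration has to be controlled, and racemic intermediates converge on it.

**Step 1**
Reactants: 1 undecanal; 2 furfural (furan-2-carbaldehyde)
Product: 4 rac-1-(furan-2-yl)-1-hydroxydodecan-2-one, via Breslow enaminol 3 (not isolated)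
Conditions: 1 (1.5 equiv), 2 (1.0 equiv), 2-(pentafluorophenyl)-5,6,7,8-tetrahydro-[1,2,4]triazolo[4,3-a]pyridin-2-ium tetrafluoroborate (5 mol %), i-Pr2NEt (1.0 equiv), CH2Cl2, 70 °C (sealed tube), argon
Reagents that add atoms: none
Why: In this carbene-catalysed crossed benzoin (acyloin) reaction the electron-poor triazolylidene adds to the unhindered aliphatic aldehyde 1, proton transfer gives Breslow enaminol 3 (an unmasked undecanoyl anion equivalent), and 3 attacks the more electrophilic heteroaromatic aldehyde 2 under kinetic control, which joins two formerly electrophilic CHO carbons with the ketone on the alkyl side and leaves a racemic carbinol centre that does not matter because it is planarised in step 2.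

**Step 2**
Reactants: 4 rac-1-(furan-2-yl)-1-hydroxydodecan-2-one
Product: 8 rac-(4R,5R)-4,5-dihydroxy-5-undecanoylcyclopent-2-en-1-one (C4-OH cis to the acyl group), via furan endoperoxide 5 (not isolated), via Z-oxoenal 6 (not isolated), via pyranone hemiacetal 7 (not isolated)
Conditions: O2, hν (white LED), 5,10,15,20-tetraphenylporphyrin (1 mol %), CH2Cl2, −78 °C; Me2S (3 equiv), −78 → 0 °C; then MgBr2·OEt2 (2 equiv), i-Pr2NEt (2.5 equiv), −20 → 0 °C; aq NH4Cl
Reagents that add atoms: dioxygen, O=O
Why: Proposed new method: singlet oxygen adds [4+2] to the furan and Me2S reduces endoperoxide 5 to Z-oxoenal 6 (resting as its hemiacetal 7, a photooxygenative Achmatowicz reaction), so no oxidant remains when the very enolisable 2-hydroxy-1,3-diketone appears, then soft enolisation gives the magnesium 1,3-diketonate of 6, which closes by a Baldwin-favoured 5-(enolexo)-exo-trig intramolecular aldol in which the aldehyde oxygen must bind the divalent magnesium held between the two diketonate oxygens and so points away from the C5-OH, placing the new C4-OH cis to the undecanoyl group and trans to the tertiary OH; the closest known reaction types are the amine-mediated isomerisation of Achmatowicz pyranones to trans-4,5-dihydroxycyclopent-2-enones and magnesium-mediated soft-enolisation aldol reactions.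

**Step 3**
Reactants: 8 rac-(4R,5R)-4,5-dihydroxy-5-undecanoylcyclopent-2-en-1-one
Product: 9 1-[(1r,2R,5S)-1,2,5-trihydroxycyclopent-3-en-1-yl]undecan-1-one (meso)
Conditions: NaBH4 (0.6 equiv, in portions), CeCl3·7H2O (1.2 equiv), MeOH, −78 °C, 30 min; aq NH4Cl
Reagents that add atoms: none
Why: In this Luche reduction trivalent cerium enforces 1,2-attack on the flat, more Lewis-basic enone carbonyl, which should react faster than the neopentyl-type acyclic ketone, and hydride arrives on the face that carries only the small tertiary OH (anti to the undecanoyl group and to the C4-OH), so the new carbinol is cis to the C4-OH and both enantiomers of 8 give the same meso triol.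

**Step 4**
Reactants: 9 1-[(1r,2R,5S)-1,2,5-trihydroxycyclopent-3-en-1-yl]undecan-1-one
Product: 10 (1R,2r,3S)-2-hydroxy-2-undecanoylcyclopent-4-ene-1,3-diyl diacetate (target)
Conditions: Ac2O (2.5 equiv), pyridine (6 equiv), CH2Cl2, 0 °C → rt
Reagents that add atoms: acetic anhydride, CC(=O)OC(C)=O
Why: In this chemoselective O-acetylation the two secondary allylic alcohols acylate readily, whereas the hindered tertiary α-ketol OH stays free without forcing conditions and cannot pick up an acetyl by migration because it is trans to both acetates, and no stereocentre is touched.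

**Compound list**
1 | undecanal | CCCCCCCCCCC=O | starting material
2 | furfural (furan-2-carbaldehyde) | O=Cc1ccco1 | starting material
3 | 1-[2-(pentafluorophenyl)-5,6,7,8-tetrahydro-[1,2,4]triazolo[4,3-a]pyridin-3(2H)-ylidene]undecan-1-ol (Breslow enaminol) | CCCCCCCCCCC(O)=C1N(c2c(F)c(F)c(F)c(F)c2F)N=C2CCCCN12 | intermediate
4 | rac-1-(furan-2-yl)-1-hydroxydodecan-2-one | CCCCCCCCCCC(=O)C(O)c1ccco1 | intermediate
5 | 1-hydroxy-1-(2,3,7-trioxabicyclo[2.2.1]hept-5-en-1-yl)dodecan-2-one (furan endoperoxide, stereoisomer mixture) | CCCCCCCCCCC(=O)C(O)C12OOC(O1)C=C2 | intermediate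
6 | (2Z)-5-hydroxy-4,6-dioxohexadec-2-enal | CCCCCCCCCCC(=O)C(O)C(=O)/C=C\C=O | intermediate
7 | 6-hydroxy-2-undecanoyl-2H-pyran-3(6H)-one (ring tautomer of 6, stereoisomer mixture) | CCCCCCCCCCC(=O)C1OC(O)C=CC1=O | intermediate
8 | rac-(4R,5R)-4,5-dihydroxy-5-undecanoylcyclopent-2-en-1-one (trans-diol, C4-OH cis to the acyl group; one enantiomer drawn) | CCCCCCCCCCC(=O)[C@@]1(O)C(=O)C=C[C@H]1O | intermediate
9 | 1-[(1r,2R,5S)-1,2,5-trihydroxycyclopent-3-en-1-yl]undecan-1-one (meso; both secondary OH cis to the acyl group, tertiary OH on the other face) | CCCCCCCCCCC(=O)[C@@]1(O)[C@@H](O)C=C[C@H]1O | intermediate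
10 | (1R,2r,3S)-2-hydroxy-2-undecanoylcyclopent-4-ene-1,3-diyl diacetate (meso) | CCCCCCCCCCC(=O)[C@@]1(O)[C@@H](OC(C)=O)C=C[C@H]1OC(C)=O | target

**Totals**
Total step count: 4. Longest linear sequence: 4 (1 + 2 → 4 → 8 → 9 → 10).

**Steps most likely to fail**

Step 2 carries the most risk. The endoperoxide may collapse to a hydroxybutenolide, the tricarbonyl may decompose, or the aldol may give the cis-diol. The fallback sets out from 4 and returns at 8. A Piancatelli rearrangement of 4 (Dy(OTf)3 10 mol %, t-BuOH/H2O, 80 °C) closes the hydroxypentadienyl cation by a conrotatory 4π process. It gives rac-trans-4-hydroxy-5-undecanoylcyclopent-2-en-1-one F4. The enolised β-diketone carbon C5 of this compound is then hydroxylated with dimethyldioxirane (acetone, −20 °C). The oxidant attacks the face opposite the C4-OH, which sets the same trans-diol by steric control and delivers 8.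

Step 3 is the second risk, because the exocyclic ketone may be reduced as well. The fallback sets out from 8 and returns at 9. Me3SiOTf (4 equiv)/Et3N in CH2Cl2 at 0 °C silylates both hydroxyls and converts the only enolisable ketone into its silyl enol ether. This gives rac-(4R,5R)-4,5-bis(trimethylsilyloxy)-5-[(1Z)-1-(trimethylsilyloxy)undec-1-en-1-yl]cyclopent-2-en-1-one F5. With i-Bu2AlH in toluene at −78 °C only the ring carbonyl is left to reduce, again from the face anti to the large side chain. The product is rac-4,5-bis(trimethylsilyloxy)-5-[(1Z)-1-(trimethylsilyloxy)undec-1-en-1-yl]cyclopent-2-en-1-ol F6, with the C1-OH cis to the C4 silyl ether. HF·pyridine in THF at 0 °C removes all three silyl groups, regenerates the ketone and gives 9.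

Step 1 is the third risk. Possible failures are furoin or undecanoin homocoupling, formation of the regioisomeric furyl ketone, and base-induced ketol transposition. The fallback sets out from 1 (and uses 2) and returns at 4. It replaces the catalytic acyl anion with a stoichiometric masked one (Corey–Seebach). Aldehyde 1 with propane-1,3-dithiol and BF3·OEt2 in CH2Cl2 gives 2-decyl-1,3-dithiane F1. n-BuLi in THF at −30 °C gives 2-decyl-2-lithio-1,3-dithiane F2. Addition of 2 at −78 °C gives rac-(2-decyl-1,3-dithian-2-yl)(furan-2-yl)methanol F3. Alkylative hydrolysis (MeI, CaCO3, MeCN/H2O, 40 °C), which leaves the furan intact, releases 4.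

**Further compounds**
F1 | step 1 | 2-decyl-1,3-dithiane | CCCCCCCCCCC1SCCCS1
F2 | step 1 | 2-decyl-2-lithio-1,3-dithiane | [Li]C1(CCCCCCCCCC)SCCCS1
F3 | step 1 | rac-(2-decyl-1,3-dithian-2-yl)(furan-2-yl)methanol | CCCCCCCCCCC1(SCCCS1)C(O)c1ccco1
F4 | step 2 | rac-trans-4-hydroxy-5-undecanoylcyclopent-2-en-1-one (one enantiomer drawn) | CCCCCCCCCCC(=O)[C@@H]1C(=O)C=C[C@H]1O
F5 | step 3 | rac-(4R,5R)-4,5-bis(trimethylsilyloxy)-5-[(1Z)-1-(trimethylsilyloxy)undec-1-en-1-yl]cyclopent-2-en-1-one (one enantiomer drawn) | CCCCCCCCC/C=C(\O[Si](C)(C)C)[C@@]1(O[Si](C)(C)C)C(=O)C=C[C@H]1O[Si](C)(C)C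
F6 | step 3 | rac-4,5-bis(trimethylsilyloxy)-5-[(1Z)-1-(trimethylsilyloxy)undec-1-en-1-yl]cyclopent-2-en-1-ol, C1-OH cis to the C4 silyl ether (one enantiomer drawn) | CCCCCCCCC/C=C(\O[Si](C)(C)C)[C@@]1(O[Si](C)(C)C)[C@@H](O)C=C[C@H]1O[Si](C)(C)C
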